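**Retrosynthetic overview**
1. The acetate and the E side-chain alkene come last: O-acetylation, and Zr-catalysed carboalumination/hydroxymethylation of terminal alkyne acid 20.
2. Ring A (second ring): Ireland–Claisen ring contraction of vinyl δ-lactone 17 forms the C1–C8a bond, sets C-1 and C-8a from a CBS-set carbinol and places the alkene at C4=C4a.
3. Lactone 17 comes from the ring-B vinyllithium (Shapiro reaction of ketone 9) and 2-methylglutaric anhydride.
4. Ketone 9 (C-5, C-6 of the target): Cu-catalysed asymmetric conjugate methylation of the flat, achiral enone 4, then enolate alkylation anti to the new methyl.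
5. Key step: ring B (first ring) is made by Birch dearomatisation of 2-methylanisole, with diene conjugation before hydrolysis so that the 2-methyl enone 4 results.

Assumption: (4-iodobut-1-yn-1-yl)trimethylsilane and 2-methylglutaric anhydride are bought as catalogue compounds, and the phosphoramidite enantiomer in step 2 is the one that gives the 3S product.

Locants in the "Why" lines are those of the target name (octahydronaphthalene numbering).

**Step 1**
Reactants: 1 2-methylanisole (1-methoxy-2-methylbenzene)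
Product: 4 2-methylcyclohex-2-en-1-one, via 1-methoxy-2-methylcyclohexa-1,4-diene 2 (not isolated), via 1-methoxy-2-methylcyclohexa-1,3-diene 3 (not isolated)
Conditions: Li, NH3(l), THF, t-BuOH, −78 to −33 °C; NH4Cl; KOt-Bu (cat.), DMSO, 25 °C; 1 M HCl, THF, 25 °C
Reagents that add atoms: water O
Why: Birch reduction gives the 1,4-diene 2, base-mediated prototropic conjugation moves the isolated double bond next to the tetrasubstituted enol ether (3), and acid hydrolysis of this dienol ether then gives the 2-methyl enone rather than the 6-methyl isomer that direct hydrolysis of 2 would give; no stereocenter is formed.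

**Step 2**
Reactants: 4 2-methylcyclohex-2-en-1-one
Product: 6 trimethyl{[(3S)-2,3-dimethylcyclohex-1-en-1-yl]oxy}silane, via dimethylaluminium enolate 5 (not isolated)
Conditions: Me3Al, CuO2CC4H3S (copper thiophene-2-carboxylate, 2 mol %), biphenol-derived bis(1-phenylethyl)amine phosphoramidite (4 mol %), Et2O, −30 °C; then Me3SiOTf, THF, −30 to 0 °C
Reagents that add atoms: trimethylaluminium C[Al](C)C; trimethylsilyl trifluoromethanesulfonate C[Si](C)(C)OS(=O)(=O)C(F)(F)F
Why: Copper-catalysed asymmetric conjugate addition of Me3Al to this enone is known chemistry; the ligand-bound methylcopper adds to one enantiotopic face of the flat enone to set the 3S methyl center (C-6 of the target), and the regiodefined aluminium enolate is kept as its silyl enol ether.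

**Step 3**
Reactants: 6 trimethyl{[(3S)-2,3-dimethylcyclohex-1-en-1-yl]oxy}silane; 7 (4-iodobut-1-yn-1-yl)trimethylsilane
Product: 9 (2R,3S)-2,3-dimethyl-2-[4-(trimethylsilyl)but-3-yn-1-yl]cyclohexan-1-one, via lithium enolate 8 (not isolated)
Conditions: MeLi, THF, 0 to 25 °C; then DMPU, 7, −78 to 0 °C
Reagents that add atoms: none
Why: MeLi cleavage of the silyl enol ether gives the regiodefined tetrasubstituted lithium enolate, whose SN2 alkylation occurs on the face anti to the neighbouring C-3 methyl, so the new quaternary center (C-5 of the target) carries the chain trans to that methyl.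

**Step 4**
Reactants: 9 (2R,3S)-2,3-dimethyl-2-[4-(trimethylsilyl)but-3-yn-1-yl]cyclohexan-1-one; 10 2,4,6-triisopropylbenzenesulfonohydrazide
Product: 11 N'-{(2R,3S)-2,3-dimethyl-2-[4-(trimethylsilyl)but-3-yn-1-yl]cyclohexylidene}-2,4,6-triisopropylbenzenesulfonohydrazide
Conditions: HCl (cat.), THF, 25 °C
Reagents that add atoms: none
Why: Acid-catalysed condensation of the ketone with the sulfonyl hydrazide gives the trisylhydrazone needed for the Shapiro reaction; no stereocenter is touched.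

**Step 5**
Reactants: 11 trisylhydrazone; 12 2-methylglutaric anhydride (3-methyloxane-2,6-dione)
Product: 15 methyl 5-{(5S,6R)-5,6-dimethyl-6-[4-(trimethylsilyl)but-3-yn-1-yl]cyclohex-1-en-1-yl}-2-methyl-5-oxopentanoate (both C-2 epimers), via vinyllithium 13 (not isolated), via lithium carboxylate 14 (not isolated)
Conditions: n-BuLi (2.2 equiv), THF, −78 to 0 °C; added to 12, THF, −78 °C; then MeI, DMPU, 25 °C
Reagents that add atoms: iodomethane CI
Why: Shapiro reaction, in which the only α-CH2 is deprotonated and loss of sulfinate and N2 gives the vinyllithium regiospecifically; it opens the anhydride at the less hindered carbonyl and the carboxylate is O-methylated in the same flask, the ring stereocenters are untouched and the chain methyl center is erased later by enolisation.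

**Step 6**
Reactants: 15 methyl keto ester
Product: 17 (6R)-6-{(5S,6R)-5,6-dimethyl-6-[4-(trimethylsilyl)but-3-yn-1-yl]cyclohex-1-en-1-yl}-3-methyloxan-2-one (both C-3 epimers), via hydroxy ester 16 (not isolated)
Conditions: (S)-2-methyl-CBS-oxazaborolidine (20 mol %), catecholborane, toluene, −78 °C; then PPTS (cat.), toluene, 50 °C
Reagents that add atoms: none
Why: Corey–Bakshi–Shibata reduction, in which the (S)-oxazaborolidine treats the alkenyl group as the large substituent and delivers hydride under reagent control to give the R allylic alcohol, which closes to the δ-lactone by acid-catalysed transesterification.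

**Step 7**
Reactants: 17 vinyl δ-lactone
Product: 20 (1S,5R,6S,8aR)-5-(but-3-yn-1-yl)-1,5,6-trimethyl-1,2,3,5,6,7,8,8a-octahydronaphthalene-1-carboxylic acid, via silyl ketene acetal 18 (not isolated), via silyl ester 19 (not isolated)
Conditions: LDA (LiN(i-Pr)2), Me3SiCl, THF, −78 to 25 °C; toluene, 110 °C; then K2CO3, MeOH, 25 °C; H3O+
Reagents that add atoms: none
Why: Ireland–Claisen rearrangement of a vinyl lactone (lactone-enolate ring contraction) through a boat-like bicyclic array, so the new bond forms on the alkene face that carried the C–O bond: the R carbinol is relayed to C-8a (H α), the quaternary C-1 is fixed with CO2H trans to H-8a by the ring-constrained ketene acetal, and the alkene moves to C4=C4a; K2CO3/MeOH then cleaves the silyl ester and the alkynyl silane.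

**Step 8**
Reactants: 20 alkyne acid
Product: 22 (1S,5R,6S,8aR)-5-[(3E)-5-hydroxy-3-methylpent-3-en-1-yl]-1,5,6-trimethyl-1,2,3,5,6,7,8,8a-octahydronaphthalene-1-carboxylic acid, via alkenylalane 21 (not isolated)
Conditions: Me3Al (4 equiv), Cp2ZrCl2 (0.3 equiv), CH2Cl2, 0 to 25 °C; then (CH2O)n, THF, 25 °C; 1 M HCl
Reagents that add atoms: trimethylaluminium C[Al](C)C; paraformaldehyde (as formaldehyde) C=O
Why: Negishi zirconium-catalysed carboalumination adds methyl and aluminium syn across the terminal alkyne (methyl to the internal carbon) and the alkenylalane is trapped by formaldehyde with retention, giving the E trisubstituted allylic alcohol while the acid sits as its aluminium carboxylate.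

**Step 9**
Reactants: 22 hydroxy acid
Product: 23 (1S,5R,6S,8aR)-5-[(3E)-5-acetoxy-3-methylpent-3-en-1-yl]-1,5,6-trimethyl-1,2,3,5,6,7,8,8a-octahydronaphthalene-1-carboxylic acid (target)
Conditions: Ac2O, pyridine, DMAP (cat.), CH2Cl2, 0 °C; aq. NaHCO3, then H3O+
Reagents that add atoms: acetic anhydride CC(=O)OC(C)=O
Why: DMAP-catalysed O-acetylation of the primary allylic alcohol, with any mixed anhydride at the hindered acid hydrolysed during the bicarbonate work-up; no stereocenter is affected.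

**Compound list**
1 | 2-methylanisole | COc1ccccc1C | starting material
2 | 1-methoxy-2-methylcyclohexa-1,4-diene | COC1=C(C)CC=CC1 | intermediate
3 | 1-methoxy-2-methylcyclohexa-1,3-diene | COC1=C(C)C=CCC1 | intermediate
4 | 2-methylcyclohex-2-en-1-one | CC1=CCCCC1=O | intermediate
5 | dimethylaluminium (3S)-2,3-dimethylcyclohex-1-en-1-olate | CC1=C(O[Al](C)C)CCC[C@@H]1C | intermediate
6 | trimethyl{[(3S)-2,3-dimethylcyclohex-1-en-1-yl]oxy}silane | CC1=C(O[Si](C)(C)C)CCC[C@@H]1C | intermediate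
7 | (4-iodobut-1-yn-1-yl)trimethylsilane | C[Si](C)(C)C#CCCI | starting material
8 | lithium (3S)-2,3-dimethylcyclohex-1-en-1-olate | CC1=C(O[Li])CCC[C@@H]1C | intermediate
9 | (2R,3S)-2,3-dimethyl-2-[4-(trimethylsilyl)but-3-yn-1-yl]cyclohexan-1-one | C[Si](C)(C)C#CCC[C@@]1(C)C(=O)CCC[C@@H]1C | intermediate
10 | 2,4,6-triisopropylbenzenesulfonohydrazide | CC(C)c1cc(C(C)C)c(S(=O)(=O)NN)c(C(C)C)c1 | starting material
11 | N'-{(2R,3S)-2,3-dimethyl-2-[4-(trimethylsilyl)but-3-yn-1-yl]cyclohexylidene}-2,4,6-triisopropylbenzenesulfonohydrazide | C[Si](C)(C)C#CCC[C@@]1(C)C(=NNS(=O)(=O)c2c(C(C)C)cc(C(C)C)cc2C(C)C)CCC[C@@H]1C | intermediate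
12 | 2-methylglutaric anhydride (3-methyloxane-2,6-dione) | CC1CCC(=O)OC1=O | starting material
13 | {(5S,6R)-5,6-dimethyl-6-[4-(trimethylsilyl)but-3-yn-1-yl]cyclohex-1-en-1-yl}lithium | C[Si](C)(C)C#CCC[C@@]1(C)C([Li])=CCC[C@@H]1C | intermediate
14 | lithium 5-{(5S,6R)-5,6-dimethyl-6-[4-(trimethylsilyl)but-3-yn-1-yl]cyclohex-1-en-1-yl}-2-methyl-5-oxopentanoate | C[Si](C)(C)C#CCC[C@@]1(C)C(C(=O)CCC(C)C(=O)O[Li])=CCC[C@@H]1C | intermediate
15 | methyl 5-{(5S,6R)-5,6-dimethyl-6-[4-(trimethylsilyl)but-3-yn-1-yl]cyclohex-1-en-1-yl}-2-methyl-5-oxopentanoate | C[Si](C)(C)C#CCC[C@@]1(C)C(C(=O)CCC(C)C(=O)OC)=CCC[C@@H]1C | intermediate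
16 | methyl (5R)-5-{(5S,6R)-5,6-dimethyl-6-[4-(trimethylsilyl)but-3-yn-1-yl]cyclohex-1-en-1-yl}-5-hydroxy-2-methylpentanoate | C[Si](C)(C)C#CCC[C@@]1(C)C([C@H](O)CCC(C)C(=O)OC)=CCC[C@@H]1C | intermediate
17 | (6R)-6-{(5S,6R)-5,6-dimethyl-6-[4-(trimethylsilyl)but-3-yn-1-yl]cyclohex-1-en-1-yl}-3-methyloxan-2-one | C[Si](C)(C)C#CCC[C@@]1(C)C([C@H]2CCC(C)C(=O)O2)=CCC[C@@H]1C | intermediate
18 | trimethyl{[(2R)-2-{(5S,6R)-5,6-dimethyl-6-[4-(trimethylsilyl)but-3-yn-1-yl]cyclohex-1-en-1-yl}-5-methyl-3,4-dihydro-2H-pyran-6-yl]oxy}silane | C[Si](C)(C)C#CCC[C@@]1(C)C([C@H]2CCC(C)=C(O[Si](C)(C)C)O2)=CCC[C@@H]1C | intermediate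
19 | trimethylsilyl (1S,5R,6S,8aR)-1,5,6-trimethyl-5-[4-(trimethylsilyl)but-3-yn-1-yl]-1,2,3,5,6,7,8,8a-octahydronaphthalene-1-carboxylate | C[Si](C)(C)C#CCC[C@@]1(C)C2=CCC[C@](C)(C(=O)O[Si](C)(C)C)[C@@H]2CC[C@@H]1C | intermediate
20 | (1S,5R,6S,8aR)-5-(but-3-yn-1-yl)-1,5,6-trimethyl-1,2,3,5,6,7,8,8a-octahydronaphthalene-1-carboxylic acid | C#CCC[C@@]1(C)C2=CCC[C@](C)(C(=O)O)[C@@H]2CC[C@@H]1C | intermediate
21 | dimethylaluminium carboxylate of the (E)-2-methylalkenyl(dimethyl)alane from 20 | C[Al](C)/C=C(\C)CC[C@@]1(C)C2=CCC[C@](C)(C(=O)O[Al](C)C)[C@@H]2CC[C@@H]1C | intermediate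
22 | (1S,5R,6S,8aR)-5-[(3E)-5-hydroxy-3-methylpent-3-en-1-yl]-1,5,6-trimethyl-1,2,3,5,6,7,8,8a-octahydronaphthalene-1-carboxylic acid | OC/C=C(\C)CC[C@@]1(C)C2=CCC[C@](C)(C(=O)O)[C@@H]2CC[C@@H]1C | intermediate
23 | (1S,5R,6S,8aR)-5-[(3E)-5-acetoxy-3-methylpent-3-en-1-yl]-1,5,6-trimethyl-1,2,3,5,6,7,8,8a-octahydronaphthalene-1-carboxylic acid | CC(=O)OC/C=C(\C)CC[C@@]1(C)C2=CCC[C@](C)(C(=O)O)[C@@H]2CC[C@@H]1C | target

**Totals**
Total step count: 9. Longest linear sequence: 9 (1 to 23; compounds 7, 10 and 12 are bought).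

**Steps most likely to fail**

Step 3. The homopropargylic iodide can undergo E2 elimination instead of alkylating the hindered tetrasubstituted enolate. The fallback sets out from 6 and comes back at 9. A Mukaiyama–Michael addition of 6 to acrolein (BF3·OEt2, CH2Cl2, −78 °C), again anti to the ring methyl, gives 3-[(1R,2S)-1,2-dimethyl-6-oxocyclohexyl]propanal F1. Ohira–Bestmann homologation of the aldehyde (dimethyl (1-diazo-2-oxopropyl)phosphonate, K2CO3, MeOH) gives (2R,3S)-2-(but-3-yn-1-yl)-2,3-dimethylcyclohexan-1-one F2. C-silylation of the alkyne (LiN(SiMe3)2, Me3SiCl, THF, −78 °C) returns 9.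

Step 5. The vinyllithium may enolise the anhydride or open it at the wrong carbonyl. The fallback sets out from 11 and comes back at 17. The Shapiro vinyllithium 13 is transmetalated with ZnCl2 to chloro{(5S,6R)-5,6-dimethyl-6-[4-(trimethylsilyl)but-3-yn-1-yl]cyclohex-1-en-1-yl}zinc F3. Negishi acylation with methyl 5-chloro-5-oxopentanoate (Pd(PPh3)4, THF) gives methyl 5-{(5S,6R)-5,6-dimethyl-6-[4-(trimethylsilyl)but-3-yn-1-yl]cyclohex-1-en-1-yl}-5-oxopentanoate F4. The same CBS reduction gives methyl (5R)-5-{(5S,6R)-5,6-dimethyl-6-[4-(trimethylsilyl)but-3-yn-1-yl]cyclohex-1-en-1-yl}-5-hydroxypentanoate F5, which lactonises to (6R)-6-{(5S,6R)-5,6-dimethyl-6-[4-(trimethylsilyl)but-3-yn-1-yl]cyclohex-1-en-1-yl}oxan-2-one F6. Enolate methylation (LDA, MeI, THF, −78 °C) then gives 17.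

Step 7. The boat-like Claisen array has to form on the ring face next to the C-5/C-6 methyls and may be too slow. The fallback sets out from 9 and comes back at 20, building ring A by a Diels–Alder reaction instead. Enol triflation (KN(SiMe3)2, PhNTf2) gives (5S,6R)-5,6-dimethyl-6-[4-(trimethylsilyl)but-3-yn-1-yl]cyclohex-1-en-1-yl trifluoromethanesulfonate F7. Stille coupling with tributyl(vinyl)stannane (Pd(PPh3)4, LiCl, THF, 65 °C) gives trimethyl{4-[(1R,6S)-2-ethenyl-1,6-dimethylcyclohex-2-en-1-yl]but-1-yn-1-yl}silane F8. Cycloaddition with methacrylic acid (toluene, 110 °C, carboxyl endo) gives (1S,5R,6S,8aR)-1,5,6-trimethyl-5-[4-(trimethylsilyl)but-3-yn-1-yl]-1,2,3,5,6,7,8,8a-octahydronaphthalene-1-carboxylic acid F9, and K2CO3/MeOH gives 20. In this fallback the face selectivity at C-8a is substrate-controlled and not assured, so the C-1/C-8a diastereomer would have to be removed by chromatography.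

**Further compounds**
F1 | step 3 | 3-[(1R,2S)-1,2-dimethyl-6-oxocyclohexyl]propanal | O=CCC[C@@]1(C)C(=O)CCC[C@@H]1C
F2 | step 3 | (2R,3S)-2-(but-3-yn-1-yl)-2,3-dimethylcyclohexan-1-one | C#CCC[C@@]1(C)C(=O)CCC[C@@H]1C
F3 | step 5 | chloro{(5S,6R)-5,6-dimethyl-6-[4-(trimethylsilyl)but-3-yn-1-yl]cyclohex-1-en-1-yl}zinc | C[Si](C)(C)C#CCC[C@@]1(C)C([Zn]Cl)=CCC[C@@H]1C
F4 | step 5 | methyl 5-{(5S,6R)-5,6-dimethyl-6-[4-(trimethylsilyl)but-3-yn-1-yl]cyclohex-1-en-1-yl}-5-oxopentanoate | C[Si](C)(C)C#CCC[C@@]1(C)C(C(=O)CCCC(=O)OC)=CCC[C@@H]1C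
F5 | step 5 | methyl (5R)-5-{(5S,6R)-5,6-dimethyl-6-[4-(trimethylsilyl)but-3-yn-1-yl]cyclohex-1-en-1-yl}-5-hydroxypentanoate | C[Si](C)(C)C#CCC[C@@]1(C)C([C@H](O)CCCC(=O)OC)=CCC[C@@H]1C
F6 | step 5 | (6R)-6-{(5S,6R)-5,6-dimethyl-6-[4-(trimethylsilyl)but-3-yn-1-yl]cyclohex-1-en-1-yl}oxan-2-one | C[Si](C)(C)C#CCC[C@@]1(C)C([C@H]2CCCC(=O)O2)=CCC[C@@H]1C
F7 | step 7 | (5S,6R)-5,6-dimethyl-6-[4-(trimethylsilyl)but-3-yn-1-yl]cyclohex-1-en-1-yl trifluoromethanesulfonate | C[Si](C)(C)C#CCC[C@@]1(C)C(OS(=O)(=O)C(F)(F)F)=CCC[C@@H]1C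
F8 | step 7 | trimethyl{4-[(1R,6S)-2-ethenyl-1,6-dimethylcyclohex-2-en-1-yl]but-1-yn-1-yl}silane | C[Si](C)(C)C#CCC[C@@]1(C)C(C=C)=CCC[C@@H]1C
F9 | step 7 | (1S,5R,6S,8aR)-1,5,6-trimethyl-5-[4-(trimethylsilyl)but-3-yn-1-yl]-1,2,3,5,6,7,8,8a-octahydronaphthalene-1-carboxylic acid | C[Si](C)(C)C#CCC[C@@]1(C)C2=CCC[C@](C)(C(=O)O)[C@@H]2CC[C@@H]1C
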